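The isoflavone is opened at both bonds to the C4 carbonyl: C4–C4a to ring A and C4–C3, the carbon bearing ring B. Since C4 sits between an aryl carbon and a vinylic carbon, it can come from carbon monoxide: one palladium-catalysed carbonylative Suzuki–Miyaura coupling joins a mirror-symmetric ring A iodide (iodine flanked by two MOM ethers, OMe para) to the 1-arylvinyl pinacol boronate of ring B. The aryl vinyl ketone so formed contains the complete isoflavone carbon framework, C2 being a terminal methylene. Deprotection, oxidative 6-endo closure of O1–C2, then O-allylation, Claisen shift to C6 and cross-metathesis finish the prenylated target.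

Key step: step 5

Remark: the target has no stereocentre and no stereogenic double bond; atoms are numbered as in chromen-4-one (O1, C2, C3, C4, C4a, C5–C8, C8a), ring B is the 2,4,5-trimethoxyphenyl group at C3, and MOM is methoxymethyl.

Step 1
Reactants: 1 5-methoxyresorcinol
Product: 2 1-methoxy-3,5-bis(methoxymethoxy)benzene
Conditions: MOMCl, K2CO3, acetone, 0 °C to rt
Reagents that add atoms: chloromethyl methyl ether (MOMCl), COCCl
Why: Williamson-type O-alkylation of both phenols with the reactive alpha-chloro ether gives the bis-acetal, which masks the phenols and provides two cooperating directing groups for step 2 (MOM protection).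

Step 2
Reactants: 2 1-methoxy-3,5-bis(methoxymethoxy)benzene
Product: 4 2-iodo-5-methoxy-1,3-bis(methoxymethoxy)benzene, via aryllithium 3 (not isolated)
Conditions: n-BuLi, TMEDA, THF, 0 °C; then I2, −78 °C to rt
Reagents that add atoms: n-butyllithium, [Li]CCCC (lithium of intermediate 3 only); iodine, II
Why: Directed ortho-metalation should occur at the CH flanked by two chelating MOM ethers, a better site than those between one MOM ether and the methoxy group, and the aryllithium is then trapped by I2 (lithiation–iodination).

Step 3
Reactants: 5 2,4,5-trimethoxyacetophenone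
Product: 7 1-(2,4,5-trimethoxyphenyl)ethenyl trifluoromethanesulfonate, via potassium enolate 6 (not isolated)
Conditions: KN(SiMe3)2, THF, −78 °C; then PhNTf2, −78 to 0 °C; cold aq. NaOH wash, Et3N-deactivated silica, used at once
Reagents that add atoms: potassium bis(trimethylsilyl)amide, C[Si](C)(C)[N-][Si](C)(C)C.[K+] (potassium of intermediate 6 only); N-phenylbis(trifluoromethanesulfonimide), O=S(=O)(N(c1ccccc1)S(=O)(=O)C(F)(F)F)C(F)(F)F
Why: Deprotonation of the methyl ketone gives the only possible enolate, and its O-sulfonylation by PhNTf2 delivers the 1-arylvinyl triflate (enol triflate formation), which is handled cold and base-washed because the electron-rich aryl group makes it prone to ionisation.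

Step 4
Reactants: 7 1-(2,4,5-trimethoxyphenyl)ethenyl trifluoromethanesulfonate; 8 bis(pinacolato)diboron
Product: 9 4,4,5,5-tetramethyl-2-[1-(2,4,5-trimethoxyphenyl)ethenyl]-1,3,2-dioxaborolane
Conditions: PdCl2(PPh3)2 (3 mol %), PPh3 (6 mol %), KOPh, toluene, 50 °C
Reagents that add atoms: none
Why: Miyaura borylation, in which zerovalent palladium inserts into the vinyl C–OTf bond, the phenoxide-activated diboron transmetalates and reductive elimination gives the alkenyl boronate, with the weak base and low temperature suppressing coupling of the product with unreacted triflate.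

Step 5
Reactants: 4 2-iodo-5-methoxy-1,3-bis(methoxymethoxy)benzene; 9 4,4,5,5-tetramethyl-2-[1-(2,4,5-trimethoxyphenyl)ethenyl]-1,3,2-dioxaborolane; 10 carbon monoxide
Product: 11 1-[4-methoxy-2,6-bis(methoxymethoxy)phenyl]-2-(2,4,5-trimethoxyphenyl)prop-2-en-1-one
Conditions: Pd(OAc)2 (5 mol %), di(1-adamantyl)-n-butylphosphine (10 mol %), K2CO3, CO (5 bar), toluene/H2O, 80 °C, slow addition of 9
Reagents that add atoms: none
Why: Pd(OAc)2 is reduced in situ to a zerovalent palladium–phosphine complex that adds oxidatively into the C–I bond of 4; CO then coordinates and the electron-rich aryl group migrates onto it to give an aroyl palladium iodide, which creates the C4–C4a bond. Carbonate-activated boronate 9 transfers its 1-arylvinyl group to palladium and reductive elimination forms the C3–C4 bond, releasing enone 11 and the catalyst. The closest known reaction type is the carbonylative Suzuki–Miyaura coupling of di-ortho-substituted aryl iodides with alkenylboron reagents under Pd(OAc)2/di(1-adamantyl)alkylphosphine catalysis. No ring is closed and no stereocentre is created. The selectivity required is acyl coupling over direct aryl–vinyl coupling, and it is secured by the two ortho MOM-oxy groups of 4, which slow transmetalation at the crowded arylpalladium stage while CO insertion relieves that crowding, reinforced by CO pressure, the bulky phosphine and slow addition of 9. Because 4 is symmetric, either ortho oxygen of 11 can later serve as O1 and the other becomes the 5-OH.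

Step 6
Reactants: 11 1-[4-methoxy-2,6-bis(methoxymethoxy)phenyl]-2-(2,4,5-trimethoxyphenyl)prop-2-en-1-one
Product: 12 1-(2,6-dihydroxy-4-methoxyphenyl)-2-(2,4,5-trimethoxyphenyl)prop-2-en-1-one
Conditions: conc. HCl (cat.), MeOH/THF, 40 °C
Reagents that add atoms: none
Why: Acid-catalysed acetal exchange with methanol cleaves both MOM ethers, which are activated by the ortho carbonyl group, while the mild temperature limits conjugate addition to the enone (MOM deprotection).

Step 7
Reactants: 12 1-(2,6-dihydroxy-4-methoxyphenyl)-2-(2,4,5-trimethoxyphenyl)prop-2-en-1-one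
Product: 13 5-hydroxy-7-methoxy-3-(2,4,5-trimethoxyphenyl)-4H-chromen-4-one
Conditions: Pd(OAc)2 (10 mol %), O2 (1 atm), DMSO, 60 °C
Reagents that add atoms: none
Why: Wacker-type oxidative cyclisation, in which divalent palladium activates the 1,1-disubstituted alkene, one of the two equivalent phenols adds to the terminal methylene in 6-endo mode to form O1–C2, beta-hydride elimination from C2 installs the C2=C3 double bond and O2 reoxidises zerovalent palladium, leaving the second phenol as the chelated 5-OH.

Step 8
Reactants: 13 5-hydroxy-7-methoxy-3-(2,4,5-trimethoxyphenyl)-4H-chromen-4-one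
Product: 14 7-methoxy-5-(prop-2-en-1-yloxy)-3-(2,4,5-trimethoxyphenyl)-4H-chromen-4-one
Conditions: allyl bromide, K2CO3, DMF, 60 °C
Reagents that add atoms: allyl bromide, C=CCBr
Why: Williamson etherification of the only free phenol, where the hydrogen-bonded 5-OH needs carbonate in warm DMF but the unhindered primary allylic bromide should alkylate it cleanly (O-allylation).

Step 9
Reactants: 14 7-methoxy-5-(prop-2-en-1-yloxy)-3-(2,4,5-trimethoxyphenyl)-4H-chromen-4-one
Product: 16 5-hydroxy-7-methoxy-6-(prop-2-en-1-yl)-3-(2,4,5-trimethoxyphenyl)-4H-chromen-4-one, via dienone 15 (not isolated)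
Conditions: N,N-diethylaniline, 200 °C, sealed tube
Reagents that add atoms: none
Why: Aromatic Claisen rearrangement, in which the [3,3] shift from O5 can only reach C6 because the other ortho position, C4a, is fully substituted, and tautomerisation of dienone 15 restores the chelated 5-OH.

Step 10
Reactants: 16 5-hydroxy-7-methoxy-6-(prop-2-en-1-yl)-3-(2,4,5-trimethoxyphenyl)-4H-chromen-4-one
Product: 17 5-hydroxy-7-methoxy-6-(3-methylbut-2-en-1-yl)-3-(2,4,5-trimethoxyphenyl)-4H-chromen-4-one (CNP0525254.0)
Conditions: second-generation Grubbs catalyst (5 mol %), 2-methyl-2-butene (excess), CH2Cl2, 35 °C, sealed tube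
Reagents that add atoms: 2-methyl-2-butene, CC=C(C)C
Why: Olefin cross-metathesis of the terminal allyl group with excess 2-methyl-2-butene exchanges the =CH2 terminus for =C(CH3)2 with loss of propene, a standard allyl-to-prenyl conversion that tolerates the phenol and the chromone and creates no stereogenic double bond.

Compound list
1 | 5-methoxyresorcinol | COc1cc(O)cc(O)c1 | starting material
2 | 1-methoxy-3,5-bis(methoxymethoxy)benzene | COCOc1cc(OC)cc(OCOC)c1 | intermediate
3 | [4-methoxy-2,6-bis(methoxymethoxy)phenyl]lithium | COCOc1cc(OC)cc(OCOC)c1[Li] | intermediate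
4 | 2-iodo-5-methoxy-1,3-bis(methoxymethoxy)benzene | COCOc1cc(OC)cc(OCOC)c1I | intermediate
5 | 2,4,5-trimethoxyacetophenone | CC(=O)c1cc(OC)c(OC)cc1OC | starting material
6 | potassium 1-(2,4,5-trimethoxyphenyl)ethen-1-olate | C=C([O-])c1cc(OC)c(OC)cc1OC.[K+] | intermediate
7 | 1-(2,4,5-trimethoxyphenyl)ethenyl trifluoromethanesulfonate | C=C(OS(=O)(=O)C(F)(F)F)c1cc(OC)c(OC)cc1OC | intermediate
8 | bis(pinacolato)diboron | CC1(C)OB(B2OC(C)(C)C(C)(C)O2)OC1(C)C | starting material
9 | 4,4,5,5-tetramethyl-2-[1-(2,4,5-trimethoxyphenyl)ethenyl]-1,3,2-dioxaborolane | C=C(B1OC(C)(C)C(C)(C)O1)c1cc(OC)c(OC)cc1OC | intermediate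
10 | carbon monoxide | [C-]#[O+] | starting material
11 | 1-[4-methoxy-2,6-bis(methoxymethoxy)phenyl]-2-(2,4,5-trimethoxyphenyl)prop-2-en-1-one | C=C(C(=O)c1c(OCOC)cc(OC)cc1OCOC)c1cc(OC)c(OC)cc1OC | intermediate
12 | 1-(2,6-dihydroxy-4-methoxyphenyl)-2-(2,4,5-trimethoxyphenyl)prop-2-en-1-one | C=C(C(=O)c1c(O)cc(OC)cc1O)c1cc(OC)c(OC)cc1OC | intermediate
13 | 5-hydroxy-7-methoxy-3-(2,4,5-trimethoxyphenyl)-4H-chromen-4-one | COc1cc(O)c2c(c1)occ(-c1cc(OC)c(OC)cc1OC)c2=O | intermediate
14 | 7-methoxy-5-(prop-2-en-1-yloxy)-3-(2,4,5-trimethoxyphenyl)-4H-chromen-4-one | C=CCOc1cc(OC)cc2occ(-c3cc(OC)c(OC)cc3OC)c(=O)c12 | intermediate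
15 | 7-methoxy-6-(prop-2-en-1-yl)-3-(2,4,5-trimethoxyphenyl)-4H-chromene-4,5(6H)-dione (racemic, transient ortho-dienone) | C=CCC1C(=O)C2=C(C=C1OC)OC=C(c3cc(OC)c(OC)cc3OC)C2=O | intermediate
16 | 5-hydroxy-7-methoxy-6-(prop-2-en-1-yl)-3-(2,4,5-trimethoxyphenyl)-4H-chromen-4-one | C=CCc1c(OC)cc2occ(-c3cc(OC)c(OC)cc3OC)c(=O)c2c1O | intermediate
17 | 5-hydroxy-7-methoxy-6-(3-methylbut-2-en-1-yl)-3-(2,4,5-trimethoxyphenyl)-4H-chromen-4-one (CNP0525254.0) | COc1cc(OC)c(-c2coc3cc(OC)c(CC=C(C)C)c(O)c3c2=O)cc1OC | target

Total step count: 10 steps.
Longest linear sequence: 8 steps (steps 1, 2, 5–10 from 1; equally steps 3, 4, 5–10 from 5).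

Steps most likely to fail

1. Step 5 (carbonylative coupling). Transmetalation may overtake CO insertion and give direct aryl–vinyl coupling, the vinyl boronate may protodeboronate or oligomerise, or the enone may suffer conjugate addition under the basic conditions. The fallback is the classical deoxybenzoin route. It sets out from compound 2, which is lithiated as in step 2 to aryllithium 3. This is added in THF at −78 °C to N-methoxy-N-methyl-2-(2,4,5-trimethoxyphenyl)acetamide F1, itself prepared from commercial 2,4,5-trimethoxyphenylacetic acid with carbonyldiimidazole and N,O-dimethylhydroxylamine hydrochloride. The Weinreb ketone synthesis should give 1-[4-methoxy-2,6-bis(methoxymethoxy)phenyl]-2-(2,4,5-trimethoxyphenyl)ethan-1-one F2. Alpha-methylenation of F2 with paraformaldehyde and diisopropylammonium trifluoroacetate in refluxing THF (Mannich-type condensation) then gives enone 11, where the route is rejoined.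

2. Step 3 (enol triflate). The electron-rich 1-arylvinyl triflate may ionise and hydrolyse back to the ketone during work-up or on silica. The fallback is a Shapiro borylation that bypasses steps 3 and 4. It sets out from compound 5, which is condensed with 2,4,6-tri(propan-2-yl)benzenesulfonohydrazide (MeOH, cat. HCl, rt) to give (E)-N'-[1-(2,4,5-trimethoxyphenyl)ethylidene]-2,4,6-tri(propan-2-yl)benzenesulfonohydrazide F3. Treatment with n-BuLi (2.2 equiv) in THF/TMEDA from −78 to 0 °C should expel arenesulfinate and N2 and give [1-(2,4,5-trimethoxyphenyl)ethenyl]lithium F4. Quenching at −78 °C with 2-isopropoxy-4,4,5,5-tetramethyl-1,3,2-dioxaborolane gives boronate 9, where the route is rejoined.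

3. Step 6 (MOM removal on the enone). A liberated phenol, or methanol, may add to the enone during the acidic deprotection and consume the alkene that step 7 needs. The fallback makes that ring closure the intended path and replaces steps 6 and 7. It sets out from compound 11, which is heated with HCl in MeOH and then with NaOAc, so that deprotection is followed by 6-endo oxa-Michael addition to racemic 5-hydroxy-7-methoxy-3-(2,4,5-trimethoxyphenyl)chroman-4-one F5. Dehydrogenation of F5 with DDQ in refluxing dioxane gives isoflavone 13, where the route is rejoined.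

Further compounds
F1 | step 5 | N-methoxy-N-methyl-2-(2,4,5-trimethoxyphenyl)acetamide | CON(C)C(=O)Cc1cc(OC)c(OC)cc1OC
F2 | step 5 | 1-[4-methoxy-2,6-bis(methoxymethoxy)phenyl]-2-(2,4,5-trimethoxyphenyl)ethan-1-one | COCOc1cc(OC)cc(OCOC)c1C(=O)Cc1cc(OC)c(OC)cc1OC
F3 | step 3 | (E)-N'-[1-(2,4,5-trimethoxyphenyl)ethylidene]-2,4,6-tri(propan-2-yl)benzenesulfonohydrazide | C/C(=N\NS(=O)(=O)c1c(C(C)C)cc(C(C)C)cc1C(C)C)c1cc(OC)c(OC)cc1OC
F4 | step 3 | [1-(2,4,5-trimethoxyphenyl)ethenyl]lithium | C=C([Li])c1cc(OC)c(OC)cc1OC
F5 | step 6 | 5-hydroxy-7-methoxy-3-(2,4,5-trimethoxyphenyl)chroman-4-one (racemic) | COc1cc(O)c2c(c1)OCC(c1cc(OC)c(OC)cc1OC)C2=O
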